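**Retrosynthetic overview**

- The triene is made last by an E-selective Horner–Wadsworth–Emmons olefination of a ring-B-fused lactol with a myrcene-type allylic phosphonate. The ring-A enal is carried through this as its allylic alcohol and re-oxidised afterwards.
- The lactol comes from a cis-fused unsaturated δ-lactone (a temporary third ring). It is built on the spiro β-hydroxy ketone by ynoate Michael addition, hydroxyl-directed reduction (sets C1) and thermodynamic lactonisation (sets C2 and the side-chain alkene geometry).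
- The ring-A enal comes from the isopropenyl group of carvone by ene chlorination, N-oxide oxidation and double-bond isomerisation. The carvone stereocentre is destroyed only after it has controlled C6 and C10.
- The spiro[4.5]decane comes from a cyclohexenyl cyclobutanol by a light-driven radical-cation semipinacol ring expansion (forms ring B and the C5 quaternary centre) coupled to radical allylation at C10.
- Ring order: ring A is bought in (S)-carvone, ring B is made by cyclobutanol ring expansion, then the lactone ring is formed and opened again in the olefination.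

Assumption: compounds 1, 6, 9, 16, 26 and 27 are bought; spiro compounds are numbered as spiro[4.5]decanes (ring B = C1–C5, ring A = C5–C10, C5 spiro, C6 = C(CH3)OH, C9 = isopropenyl carbon, C10 = chain carbon).

**Route**

Step 1
Reactants: 1 (S)-(+)-carvone
Product: 2 trans-carvone oxide (1S,4S,6S)-1-methyl-4-(prop-1-en-2-yl)-7-oxabicyclo[4.1.0]heptan-2-one
Conditions: 30% H2O2, aq. NaOH, MeOH, 0 °C
Reagents that add atoms: hydrogen peroxide (OO)
Why: Weitz–Scheffer nucleophilic epoxidation in which hydroperoxide adds to the enone β-carbon anti to the isopropenyl group, so the future C6–O bond is set trans to it.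

Step 2
Reactants: 2 trans-carvone oxide
Product: 3 (1S,4S)-1-methyl-4-(prop-1-en-2-yl)cyclohexane-1,2-diol (both C2 epimers)
Conditions: LiAlH4, THF, 0 → 25 °C
Reagents that add atoms: none
Why: Hydride reduces the ketone and opens the oxirane by SN2 attack at the secondary carbon, so the tertiary C–O centre is untouched; the new carbinol centre is removed in step 3.

Step 3
Reactants: 3 diol
Product: 4 (2S,5S)-2-hydroxy-2-methyl-5-(prop-1-en-2-yl)cyclohexan-1-one
Conditions: IBX, EtOAc, 75 °C
Reagents that add atoms: none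
Why: IBX oxidises the secondary hydroxyl of a 1,2-diol to the α-ketol without C–C cleavage and leaves the tertiary alcohol and the alkene alone.

Step 4
Reactants: 4 hydroxy ketone
Product: 5 (E)-2,4,6-triisopropylbenzenesulfonylhydrazone of 4
Conditions: 2,4,6-(i-Pr)3C6H2SO2NHNH2, cat. HCl, MeOH, 25 °C
Reagents that add atoms: 2,4,6-triisopropylbenzenesulfonyl hydrazide (CC(C)c1cc(C(C)C)c(S(=O)(=O)NN)c(C(C)C)c1)
Why: Hydrazone condensation, giving the E isomer with the sulfonamide turned away from the quaternary carbon.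

Step 5
Reactants: 5 trisylhydrazone; 6 cyclobutanone
Product: 8 1-[(3S,6S)-6-hydroxy-6-methyl-3-(prop-1-en-2-yl)cyclohex-1-en-1-yl]cyclobutan-1-ol, via dilithio vinyl alkoxide 7 (not isolated)
Conditions: n-BuLi (3.3 equiv), THF, −78 → 0 °C; then 6, −78 °C; aq. NH4Cl
Reagents that add atoms: none
Why: Shapiro reaction, regiospecific because only the CH2 side carries α-hydrogens, followed by 1,2-addition of the vinyllithium to the strained ketone; no stereocentre is formed or touched.

Step 6
Reactants: 8 cyclohexenyl cyclobutanol diol; 9 allyl phenyl sulfone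
Product: 12 (5R,6S,9S,10R)-6-hydroxy-6-methyl-9-(prop-1-en-2-yl)-10-(prop-2-en-1-yl)spiro[4.5]decan-1-one, via cyclic dimethylsilylene 10 (not isolated), via silyl sulfinate ester 11 (not isolated)
Conditions: Me2Si(NMe2)2, PhMe, 60 °C, evaporate; then 9 (5 equiv), 2,4,6-triphenylpyrylium tetrafluoroborate (5 mol%), ClCH2CH2Cl, 427 nm LEDs, 25 °C; then AcOH, THF–H2O
Reagents that add atoms: none
Why: Proposed new method: the excited pyrylium (E* about +2.3 V vs SCE) oxidises the trisubstituted alkene of 10 to its radical cation, the cationic C5 triggers a semipinacol 1,2-shift of a cyclobutane CH2 (strain release, silyloxy push) that forms ring B and the quaternary C5, the resulting secondary C10 radical is trapped by allyl phenyl sulfone (SH2′ allylation) and the expelled PhSO2 radical is reduced by the pyranyl radical to sulfinate, which takes the silyl cation (redox-neutral chain of events); the six-membered silylene holds both oxygens on one face of the alkene so only the cyclobutane carbon on the opposite face (the face of the C6 methyl) is aligned to migrate, which places C1 cis to the C6 oxygen, and the allyl group then enters C10 equatorially, anti to the C9 isopropenyl group, because axial attack is blocked by the syn-axial C6 methyl; the closest known reactions are photoredox radical-addition/semipinacol ring expansions of alkenyl cyclobutanols, alkene radical-cation functionalisation with photo-oxidants, and radical allylation with allyl sulfones.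

Step 7
Reactants: 12 allyl spiro ketone
Product: 14 (5R,6S,9S,10R)-6-hydroxy-10-(3-hydroxypropyl)-6-methyl-9-(prop-1-en-2-yl)spiro[4.5]decan-1-one, via trialkylborane 13 (not isolated)
Conditions: Sia2BH (from BH3·THF and 2-methylbut-2-ene), THF, 0 °C; then 30% H2O2, aq. NaHCO3
Reagents that add atoms: hydrogen peroxide (OO)
Why: Anti-Markovnikov hydroboration–oxidation in which the hindered dialkylborane takes the monosubstituted allyl alkene much faster than the 1,1-disubstituted isopropenyl alkene or the neopentyl ketone.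

Step 8
Reactants: 14 keto diol
Product: 15 (5R,6S,9S,10R)-10-{3-[(tert-butyldimethylsilyl)oxy]propyl}-6-hydroxy-6-methyl-9-(prop-1-en-2-yl)spiro[4.5]decan-1-one
Conditions: TBSCl, imidazole, CH2Cl2, 0 °C
Reagents that add atoms: tert-butyldimethylsilyl chloride (CC(C)(C)[Si](C)(C)Cl)
Why: Silylation selective for the primary hydroxyl over the hindered tertiary one; it keeps a nucleophilic primary alkoxide out of the ynoate addition in step 10.

Step 9
Reactants: 16 tert-butyldimethyl(prop-2-yn-1-yloxy)silane
Product: 18 methyl 4-[(tert-butyldimethylsilyl)oxy]but-2-ynoate, via lithium acetylide 17 (not isolated)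
Conditions: n-BuLi, THF, −78 °C; then ClCO2Me
Reagents that add atoms: methyl chloroformate (COC(=O)Cl)
Why: Acylation of a lithium acetylide with a chloroformate.

Step 10
Reactants: 15 silyl ether ketone; 18 ynoate
Product: 19 methyl (2E)-4-[(tert-butyldimethylsilyl)oxy]-3-[(2S,5R,6S,9S,10R)-10-{3-[(tert-butyldimethylsilyl)oxy]propyl}-6-hydroxy-6-methyl-1-oxo-9-(prop-1-en-2-yl)spiro[4.5]decan-2-yl]but-2-enoate (productive isomer of an E/Z and C2-epimer mixture)
Conditions: LiN(i-Pr)2 (2.2 equiv), THF, −78 °C; then 18, −78 → −40 °C; AcOH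
Reagents that add atoms: none
Why: Michael addition of the alkoxide–enolate dianion (C2 is the only enolisable carbon and the dianion cannot undergo retro-aldol cleavage) to the ynoate; alkene geometry and C2 are not yet fixed and converge in step 11.

Step 11
Reactants: 19 keto ester
Product: 21 cis-fused unsaturated δ-lactone (5,6-dihydro-2H-pyran-2-one fused to C1–C2 of ring B with O on C1 and the CH2OTBS-bearing alkene carbon on C2), via hydroxy ester 20 (not isolated)
Conditions: Me4NBH(OAc)3, MeCN–AcOH, −20 °C; then DBU, PhMe, 60 °C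
Reagents that add atoms: none
Why: Evans–Saksena directed reduction delivers hydride from the borohydride bound to the C6 hydroxyl onto the carbonyl face syn to C6, giving the C1 hydroxyl anti to C6 (1R); DBU then equilibrates alkene position, geometry and C2 through the dienolate, and lactonisation drains the mixture into the more stable cis-fused lactone, which sets C2 (S) and locks the side-chain alkene with the carbonyl carbon cis to C2.

Step 12
Reactants: 21 lactone
Product: 22 allylic chloride (the C9 substituent is now 3-chloroprop-1-en-2-yl)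
Conditions: Ca(OCl)2, CO2 (solid), CH2Cl2–H2O, 0 °C
Reagents that add atoms: calcium hypochlorite ([Ca+2].[O-]Cl.[O-]Cl)
Why: Ene-type chlorination by HOCl of the only electron-rich alkene (isopropenyl); the lactone enoate is inert.

Step 13
Reactants: 22 allylic chloride
Product: 23 2-substituted acrolein (the C9 substituent is now 3-oxoprop-1-en-2-yl)
Conditions: Me3NO, DMSO, 25 °C
Reagents that add atoms: trimethylamine N-oxide (C[N+](C)(C)[O-])
Why: Kornblum-type oxidation (Ganem variant): the N-oxide oxygen displaces the allylic chloride and elimination of trimethylamine gives the aldehyde.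

Step 14
Reactants: 23 2-substituted acrolein
Product: 24 tetrasubstituted enal lactone (C9=C(CH3)CHO with CHO cis to C10)
Conditions: RuHCl(CO)(PPh3)3 (5 mol%), PhMe, 80 °C
Reagents that add atoms: none
Why: Metal-hydride addition/β-hydride elimination moves the exocyclic double bond into the conjugated tetrasubstituted position (the C9 stereocentre is deliberately destroyed); in the elimination the methyl group turns to the less hindered C8 side, so the formyl group ends cis to C10.

Step 15
Reactants: 24 enal lactone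
Product: 25 lactol allylic alcohol (lactone C=O reduced to the hemiacetal and the ring-A CHO reduced to CH2OH)
Conditions: i-Bu2AlH (6 equiv), CH2Cl2, −78 °C; Rochelle salt
Reagents that add atoms: none
Why: DIBAL reduction stops at the lactol because the tetrahedral aluminate is stable at −78 °C, and reduces the enal 1,2 to the allylic alcohol, which masks it during the olefination; both alkene geometries are untouched.

Step 16
Reactants: 26 2-methylprop-2-en-1-ol; 27 1-bromo-3-methylbut-2-ene
Product: 29 6-methyl-2-methylidenehept-5-en-1-ol, via dilithio methallyl alkoxide 28 (not isolated)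
Conditions: n-BuLi (2.2 equiv), TMEDA, Et2O, 0 → 25 °C; then 27, −78 → 25 °C
Reagents that add atoms: none
Why: SN2 alkylation of the methallyl alcohol dianion at its allylic carbon by prenyl bromide.

Step 17
Reactants: 29 allylic alcohol
Product: 30 2-(bromomethyl)-6-methylhepta-1,5-diene
Conditions: PBr3, Et2O, −10 °C
Reagents that add atoms: phosphorus tribromide (BrP(Br)Br)
Why: Conversion of a primary allylic alcohol to the bromide; allylic transposition would give the same compound.

Step 18
Reactants: 30 allylic bromide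
Product: 31 diethyl (6-methyl-2-methylidenehept-5-en-1-yl)phosphonate
Conditions: P(OEt)3, 120 °C
Reagents that add atoms: triethyl phosphite (CCOP(OCC)OCC)
Why: Michaelis–Arbuzov reaction.

Step 19
Reactants: 25 lactol allylic alcohol; 31 allylic phosphonate
Product: 32 bis-TBS triene tetraol (target skeleton with the ring-A aldehyde as CH2OH and TBS on the side-chain allylic oxygen and the hydroxypropyl oxygen)
Conditions: 31 (5 equiv), n-BuLi, THF–DMPU, −78 → 25 °C
Reagents that add atoms: none
Why: Horner–Wadsworth–Emmons olefination of the hydroxy enal released from the lactolate; allylic phosphonate anions react at the α-carbon and give the E-alkene, and the trisubstituted alkene set by the lactone is retained.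

Step 20
Reactants: 32 triene tetraol
Product: 33 bis-TBS ether of 28-deacetylbelamcandal
Conditions: MnO2, CH2Cl2, 25 °C
Reagents that add atoms: none
Why: MnO2 oxidises only the free allylic primary alcohol (the other free hydroxyls are non-allylic and the other allylic oxygen is silylated), with retention of the tetrasubstituted alkene geometry.

Step 21
Reactants: 33 bis-TBS ether
Product: 34 28-deacetylbelamcandal
Conditions: Bu4NF, AcOH, THF, 0 → 25 °C
Reagents that add atoms: none
Why: Fluoride cleavage of both silyl ethers, buffered with AcOH so the enal is not enolised.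

**Compound list**

1 | (S)-(+)-carvone, (5S)-2-methyl-5-(prop-1-en-2-yl)cyclohex-2-en-1-one | CC1=CC[C@H](C(C)=C)CC1=O | starting material
2 | trans-carvone oxide, (1S,4S,6S)-1-methyl-4-(prop-1-en-2-yl)-7-oxabicyclo[4.1.0]heptan-2-one | C[C@]12O[C@H]1C[C@H](C(C)=C)CC2=O | intermediate
3 | (1S,4S)-1-methyl-4-(prop-1-en-2-yl)cyclohexane-1,2-diol, 1-OH trans to isopropenyl, C2 epimers | C[C@@]1(O)C(O)C[C@@H](C(C)=C)CC1 | intermediate
4 | (2S,5S)-2-hydroxy-2-methyl-5-(prop-1-en-2-yl)cyclohexan-1-one | C[C@@]1(O)C(=O)C[C@@H](C(C)=C)CC1 | intermediate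
5 | (E)-2,4,6-triisopropylbenzenesulfonylhydrazone of 4 | C[C@@]1(O)/C(C[C@@H](C(C)=C)CC1)=N/NS(=O)(=O)c2c(C(C)C)cc(C(C)C)cc2C(C)C | intermediate
6 | cyclobutanone | O=C1CCC1 | starting material
7 | lithium (1S,4S)-2-lithio-1-methyl-4-(prop-1-en-2-yl)cyclohex-2-en-1-olate | C[C@@]1(O[Li])C([Li])=C[C@@H](C(C)=C)CC1 | intermediate
8 | 1-[(3S,6S)-6-hydroxy-6-methyl-3-(prop-1-en-2-yl)cyclohex-1-en-1-yl]cyclobutan-1-ol | C[C@@]1(O)C(C2(O)CCC2)=C[C@@H](C(C)=C)CC1 | intermediate
9 | allyl phenyl sulfone | C=CCS(=O)(=O)c1ccccc1 | starting material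
10 | cyclic dimethylsilylene of 8 (six-membered O–SiMe2–O ring across the two tertiary alcohols) | C[C@]12CC[C@H](C(C)=C)C=C1C1(CCC1)O[Si](C)(C)O2 | intermediate
11 | 6-O-[dimethyl(phenylsulfinyloxy)silyl] ether of 12 | C1CC[C@]2([C@H](CC=C)[C@@H](C(C)=C)CC[C@]2(C)O[Si](C)(C)OS(=O)c3ccccc3)C1=O | intermediate
12 | (5R,6S,9S,10R)-6-hydroxy-6-methyl-9-(prop-1-en-2-yl)-10-(prop-2-en-1-yl)spiro[4.5]decan-1-one; 6-OH, C1 and 10-allyl on one face of ring A, 9-isopropenyl on the other | C1CC[C@]2([C@H](CC=C)[C@@H](C(C)=C)CC[C@]2(C)O)C1=O | intermediate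
13 | bis(3-methylbutan-2-yl)borane adduct of 12 at the terminal allyl carbon | C1CC[C@]2([C@H](CCCB(C(C)C(C)C)C(C)C(C)C)[C@@H](C(C)=C)CC[C@]2(C)O)C1=O | intermediate
14 | (5R,6S,9S,10R)-6-hydroxy-10-(3-hydroxypropyl)-6-methyl-9-(prop-1-en-2-yl)spiro[4.5]decan-1-one | C1CC[C@]2([C@H](CCCO)[C@@H](C(C)=C)CC[C@]2(C)O)C1=O | intermediate
15 | (5R,6S,9S,10R)-10-{3-[(tert-butyldimethylsilyl)oxy]propyl}-6-hydroxy-6-methyl-9-(prop-1-en-2-yl)spiro[4.5]decan-1-one | C1CC[C@]2([C@H](CCCO[Si](C)(C)C(C)(C)C)[C@@H](C(C)=C)CC[C@]2(C)O)C1=O | intermediate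
16 | tert-butyldimethyl(prop-2-yn-1-yloxy)silane | C#CCO[Si](C)(C)C(C)(C)C | starting material
17 | lithium acetylide of 16 | [Li]C#CCO[Si](C)(C)C(C)(C)C | intermediate
18 | methyl 4-[(tert-butyldimethylsilyl)oxy]but-2-ynoate | COC(=O)C#CCO[Si](C)(C)C(C)(C)C | intermediate
19 | methyl (2E)-4-[(tert-butyldimethylsilyl)oxy]-3-[(2S,5R,6S,9S,10R)-10-{3-[(tert-butyldimethylsilyl)oxy]propyl}-6-hydroxy-6-methyl-1-oxo-9-(prop-1-en-2-yl)spiro[4.5]decan-2-yl]but-2-enoate | COC(=O)/C=C(/CO[Si](C)(C)C(C)(C)C)[C@@H]1CC[C@]2([C@H](CCCO[Si](C)(C)C(C)(C)C)[C@@H](C(C)=C)CC[C@]2(C)O)C1=O | intermediate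
20 | (1R,2S,5S,6S,9S,10R)-1,6-diol from reduction of 19 (1-OH cis to the C2 side chain, anti to C6) | COC(=O)/C=C(/CO[Si](C)(C)C(C)(C)C)[C@@H]1CC[C@]2([C@H](CCCO[Si](C)(C)C(C)(C)C)[C@@H](C(C)=C)CC[C@]2(C)O)[C@@H]1O | intermediate
21 | cis-fused δ-lactone: 4-(TBSO-methyl)-5,6-dihydro-2H-pyran-2-one fused to C1 (O) and C2 (C) of the spirodecane; other centres as in 20 | O=C1C=C(CO[Si](C)(C)C(C)(C)C)[C@@H]2CC[C@]3([C@H](CCCO[Si](C)(C)C(C)(C)C)[C@@H](C(C)=C)CC[C@]3(C)O)[C@@H]2O1 | intermediate
22 | lactone 21 with 3-chloroprop-1-en-2-yl at C9 | O=C1C=C(CO[Si](C)(C)C(C)(C)C)[C@@H]2CC[C@]3([C@H](CCCO[Si](C)(C)C(C)(C)C)[C@@H](C(=C)CCl)CC[C@]3(C)O)[C@@H]2O1 | intermediate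
23 | lactone 21 with 3-oxoprop-1-en-2-yl at C9 | O=C1C=C(CO[Si](C)(C)C(C)(C)C)[C@@H]2CC[C@]3([C@H](CCCO[Si](C)(C)C(C)(C)C)[C@@H](C(=C)C=O)CC[C@]3(C)O)[C@@H]2O1 | intermediate
24 | lactone with the C9 alkylidene C9=C(CH3)CHO, CHO cis to C10 | O=C1C=C(CO[Si](C)(C)C(C)(C)C)[C@@H]2CC[C@]3([C@H](CCCO[Si](C)(C)C(C)(C)C)/C(=C(/C)C=O)CC[C@]3(C)O)[C@@H]2O1 | intermediate
25 | lactol of 24 with the ring-A aldehyde reduced to CH2OH (anomer mixture) | OC1C=C(CO[Si](C)(C)C(C)(C)C)[C@@H]2CC[C@]3([C@H](CCCO[Si](C)(C)C(C)(C)C)/C(=C(/C)CO)CC[C@]3(C)O)[C@@H]2O1 | intermediate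
26 | 2-methylprop-2-en-1-ol | C=C(C)CO | starting material
27 | 1-bromo-3-methylbut-2-ene | CC(C)=CCBr | starting material
28 | dilithio 2-methylprop-2-en-1-olate (allylic C-lithio, O-lithio) | [Li]CC(=C)CO[Li] | intermediate
29 | 6-methyl-2-methylidenehept-5-en-1-ol | C=C(CO)CCC=C(C)C | intermediate
30 | 2-(bromomethyl)-6-methylhepta-1,5-diene | C=C(CBr)CCC=C(C)C | intermediate
31 | diethyl (6-methyl-2-methylidenehept-5-en-1-yl)phosphonate | CCOP(=O)(OCC)CC(=C)CCC=C(C)C | intermediate
32 | bis-TBS ether of the target skeleton with the ring-A aldehyde as CH2OH | C=C(/C=C/C=C(/CO[Si](C)(C)C(C)(C)C)[C@@H]1CC[C@]2([C@H](CCCO[Si](C)(C)C(C)(C)C)/C(=C(/C)CO)CC[C@]2(C)O)[C@@H]1O)CCC=C(C)C | intermediate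
33 | bis-TBS ether of 28-deacetylbelamcandal | C=C(/C=C/C=C(/CO[Si](C)(C)C(C)(C)C)[C@@H]1CC[C@]2([C@H](CCCO[Si](C)(C)C(C)(C)C)/C(=C(/C)C=O)CC[C@]2(C)O)[C@@H]1O)CCC=C(C)C | intermediate
34 | 28-deacetylbelamcandal, (1R,2S,5S,6S,10R) in spirodecane numbering | C=C(/C=C/C=C(/CO)[C@@H]1CC[C@]2([C@H](CCCO)/C(=C(/C)C=O)CC[C@]2(C)O)[C@@H]1O)CCC=C(C)C | target

**Step count and risks**

Total step count: 21. Longest linear sequence: 17 steps (1–8, 10–15, 19–21) from (S)-carvone; steps 9 and 16–18 are side branches.

The three steps most likely to fail: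

Step 6, the new reaction. The oxygen-flanked alkene may be slow to oxidise, the silylene may be lost before the shift, and the allyl group may enter C10 from the wrong face. The fallback uses known chemistry and sets out from 8. Hydroxyl-directed epoxidation with VO(acac)2 and t-BuOOH on the face of the ring hydroxyl gives the epoxy diol F1. BF3·OEt2 then triggers the stereospecific epoxy-alcohol semipinacol ring expansion (the CH2 migrates anti to the breaking C–O bond) to the dihydroxy spiro ketone F2. PhOC(S)Cl, pyridine and DMAP convert its secondary C10 hydroxyl into the phenyl thionocarbonate F3. Radical allylation with allyltributylstannane (Bu3SnCH2CH=CH2) and AIBN in benzene at 80 °C comes back to the route at 12.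

Step 10, the dianion Michael addition. The enolate may attack the ester carbonyl or the adduct may close to a pyranone. The fallback sets out from 15. Palladium-catalysed α-alkenylation of the ketone (Pd2(dba)3, Q-Phos, LiN(SiMe3)2, 2-bromo-3-[(tert-butyldimethylsilyl)oxy]prop-1-ene) gives the 2-alkenyl ketone F4. Evans–Saksena reduction with Me4NBH(OAc)3 gives the diol F5. Acryloyl chloride and i-Pr2NEt acylate the secondary hydroxyl to the acrylate F6. Ring-closing metathesis with the second-generation Grubbs catalyst, followed by DBU to settle the cis ring fusion, comes back at 21.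

Step 14, the isomerisation to the tetrasubstituted enal. It may stall or give the wrong alkene geometry, since the two geometric isomers are expected to be close in energy and the selectivity is kinetic.

Further compounds
F1 | step 6 | epoxide of 8 on the face of the ring hydroxyl (1-(2,3-epoxycyclohexyl)cyclobutanol, oxirane O cis to the C–OH oxygen) | C[C@@]1(O)[C@]2(C3(O)CCC3)O[C@@H]2[C@@H](C(C)=C)CC1
F2 | step 6 | 6,10-dihydroxy-6-methyl-9-(prop-1-en-2-yl)spiro[4.5]decan-1-one, 10-OH cis to 6-OH and to C1 | C1CC[C@]2([C@H](O)[C@@H](C(C)=C)CC[C@]2(C)O)C1=O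
F3 | step 6 | O-phenyl thionocarbonate of F2 at the C10 oxygen | C1CC[C@]2([C@H](OC(=S)Oc3ccccc3)[C@@H](C(C)=C)CC[C@]2(C)O)C1=O
F4 | step 10 | ketone 15 carrying 3-[(tert-butyldimethylsilyl)oxy]prop-1-en-2-yl at C2 | C=C(CO[Si](C)(C)C(C)(C)C)[C@@H]1CC[C@]2([C@H](CCCO[Si](C)(C)C(C)(C)C)[C@@H](C(C)=C)CC[C@]2(C)O)C1=O
F5 | step 10 | 1,6-diol from F4, 1-OH cis to the C2 alkenyl group | C=C(CO[Si](C)(C)C(C)(C)C)[C@@H]1CC[C@]2([C@H](CCCO[Si](C)(C)C(C)(C)C)[C@@H](C(C)=C)CC[C@]2(C)O)[C@@H]1O
F6 | step 10 | acrylate ester of F5 at the C1 oxygen | C=C(CO[Si](C)(C)C(C)(C)C)[C@@H]1CC[C@]2([C@H](CCCO[Si](C)(C)C(C)(C)C)[C@@H](C(C)=C)CC[C@]2(C)O)[C@@H]1OC(=O)C=C
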